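**Retrosynthetic overview**

1. Numbering follows 1,2-dihydronaphthalene: C1 carries the aryl group, C2 the acetoxymethyl group, C3 the formyl group, C4 is the vinylic CH; ring A is the fused benzene ring (C4a–C8a, 6-OMe, 7-OH), ring B the carbocycle, ring C the pendant 4-hydroxy-3-methoxyphenyl ring. Ring B is opened at C3=C4 and at C1–C8a, a [3+3] disconnection into vanillin (ring A plus C4) and a γ-lactol (C1–C2–C3–CHO) that already carries ring C and the acetate.
2. Enabling feature: ring A plus C4 is a vanillin unit, electrophilic at the aldehyde carbon C4 and nucleophilic at ring carbon C8a (para to the 6-OMe). C3 is α to the formyl group (enol carbon), and C1 is benzylic and para to the phenol OH of ring C, so its C–O bond can ionize to a quinone methide or benzylic cation.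
3. The lactol (a temporary oxolane, ring D, with its oxygen on C1) goes back to an Evans syn-aldol of (S)-4-benzyl-3-(pent-4-enoyl)oxazolidin-2-one with O-benzylvanillin, which sets C2. Auxiliary reduction, primary acetylation, alkene cleavage and debenzylation follow.
4. Ring order: rings A and C are bought as vanillin units; ring D closes in step 5; ring B closes last, in step 7, as ring D opens, and C1 is set there trans to C2.

Key step: step 7

Assumption: lactols 12 and 13 are used as mixtures of anomers, because the anomeric carbon becomes the formyl carbon and the C1–O stereocenter is ionized in step 7; only the C2 configuration from step 2 has to be carried through.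

**Route**

Step 1
Reactants: 1 (S)-4-benzyloxazolidin-2-one; 2 pent-4-enoyl chloride
Product: 3 (S)-4-benzyl-3-(pent-4-enoyl)oxazolidin-2-one
Conditions: n-BuLi, THF, −78 °C; then 2, −78 to 0 °C
Reagents that add atoms: none
Why: N-acylation of the lithiated oxazolidinone by the acid chloride (standard attachment of an Evans auxiliary) should be clean, and no stereocenter is formed.

Step 2
Reactants: 3 (S)-4-benzyl-3-(pent-4-enoyl)oxazolidin-2-one; 4 4-(benzyloxy)-3-methoxybenzaldehyde
Product: 7 (S)-4-benzyl-3-[(S)-2-[(S)-[4-(benzyloxy)-3-methoxyphenyl](hydroxy)methyl]pent-4-enoyl]oxazolidin-2-one, via boron enolate 5 (not isolated), via boron aldolate 6 (not isolated)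
Conditions: Bu2BOTf, iPr2NEt, CH2Cl2, 0 °C; then 4, −78 to 0 °C; then pH 7 buffer, MeOH, 30% H2O2, 0 °C
Reagents that add atoms: none
Why: Evans syn-aldol reaction: the Z-boron enolate 5 should add to the aldehyde through a closed chair (Zimmerman–Traxler) transition state on the enolate face away from the benzyl group of the auxiliary, which sets the (S)-α-carbon (the later C2) and the (S)-carbinol carbon together, and the oxidative work-up frees 7 from the aldolate 6.

Step 3
Reactants: 7 (S)-4-benzyl-3-[(S)-2-[(S)-[4-(benzyloxy)-3-methoxyphenyl](hydroxy)methyl]pent-4-enoyl]oxazolidin-2-one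
Product: 8 (1S,2R)-1-[4-(benzyloxy)-3-methoxyphenyl]-2-(prop-2-en-1-yl)propane-1,3-diol
Conditions: LiBH4, MeOH (2 equiv), THF, 0 °C
Reagents that add atoms: none
Why: Reductive cleavage of the N-acyloxazolidinone by LiBH4, which attacks the exocyclic imide carbonyl, should give the 1,3-diol and the recoverable auxiliary 1 without touching the alkene, the benzyl ether or either stereocenter.

Step 4
Reactants: 8 (1S,2R)-1-[4-(benzyloxy)-3-methoxyphenyl]-2-(prop-2-en-1-yl)propane-1,3-diol
Product: 9 (R)-2-[(S)-[4-(benzyloxy)-3-methoxyphenyl](hydroxy)methyl]pent-4-en-1-yl acetate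
Conditions: AcCl (1.1 equiv), 2,4,6-collidine, CH2Cl2, −78 °C
Reagents that add atoms: acetyl chloride, CC(Cl)=O
Why: Kinetically selective acylation of the primary hydroxyl over the hindered secondary benzylic one (acid chloride with collidine at low temperature) should place the acetate of the target before any aldehyde is present.

Step 5
Reactants: 9 (R)-2-[(S)-[4-(benzyloxy)-3-methoxyphenyl](hydroxy)methyl]pent-4-en-1-yl acetate
Product: 12 [(2S,3R)-2-[4-(benzyloxy)-3-methoxyphenyl]-5-hydroxyoxolan-3-yl]methyl acetate, via triol 10 (not isolated), via hydroxy aldehyde 11 (not isolated)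
Conditions: OsO4 (2 mol %), NaIO4 (4 equiv), 2,6-lutidine, 1,4-dioxane/H2O (3:1), rt
Reagents that add atoms: osmium tetroxide, O=[Os](=O)(=O)=O (catalytic oxygen donor, reloaded by sodium periodate, [Na+].[O-]I(=O)(=O)=O)
Why: Lemieux–Johnson oxidative cleavage (catalytic dihydroxylation to 10, then periodate glycol cleavage) should give the γ-hydroxy aldehyde 11, which closes at once to the five-membered lactol by 5-exo-trig hemiacetal formation; the new anomeric center is of no consequence and the acetate and benzyl ether are inert.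

Step 6
Reactants: 12 [(2S,3R)-2-[4-(benzyloxy)-3-methoxyphenyl]-5-hydroxyoxolan-3-yl]methyl acetate
Product: 13 [(2S,3R)-5-hydroxy-2-(4-hydroxy-3-methoxyphenyl)oxolan-3-yl]methyl acetate
Conditions: H2 (1 atm), Pd/C (10 wt %), EtOAc, rt, stopped when 12 is consumed
Reagents that add atoms: none
Why: Hydrogenolysis of the aryl benzyl ether over Pd/C in neutral ethyl acetate should be faster than cleavage of the benzylic C–O bond of the lactol ring, and the acetate and both stereocenters are untouched.

Step 7
Reactants: 13 [(2S,3R)-5-hydroxy-2-(4-hydroxy-3-methoxyphenyl)oxolan-3-yl]methyl acetate; 14 vanillin (4-hydroxy-3-methoxybenzaldehyde)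
Product: 18 [(1S,2R)-3-formyl-7-hydroxy-1-(4-hydroxy-3-methoxyphenyl)-6-methoxy-1,2-dihydronaphthalen-2-yl]methyl acetate, via enol ether 15 (not isolated), via hydroxy enal 16 (not isolated), via quinone methide 17 (not isolated)
Conditions: 14 (3 equiv), CF3CO2H (10 equiv), CH2Cl2/(CF3)2CHOH (4:1), slow addition of 13 (final 0.01 M), 0 °C to rt, Ar
Reagents that add atoms: none
Why: Proposed new method: acid should equilibrate lactol 13 through its cyclic oxocarbenium ion with the enol ether 15, whose β-carbon (the later C3) attacks O-protonated vanillin 14, and loss of water should give the (E)-enal 16, the closest known reaction type being the acid-catalysed enol ether–aldehyde condensation (Müller-Cunradi–Pieroh type). In 16 the C1–O bond is benzylic and para to the free phenol, so it should ionize to the quinone methide 17 (present in acid as its O-protonated form, the benzylic cation), which is attacked by the ring A carbon para to the methoxy group (the later C8a); the closest known reaction types are the acid conversion of 2-aryltetrahydrofuran lignans into aryltetralins and the CF3CO2H cyclization of α-arylidene carbonyl compounds bearing a benzylic hydroxyl to 1-aryl-1,2-dihydronaphthalenes. Ring B closes in a 6-exo-trig Friedel–Crafts mode on the exocyclic carbon of 17, and rearomatization of ring A makes the closure irreversible. The new stereocenter C1 is set under substrate control by C2: the arene should add to the planar cation on the face anti to the acetoxymethyl group and give the 1,2-trans (1S,2R) product, while C2 is not acidified at any stage (β to the lactol carbon, not in conjugation with the enal) and should keep its configuration from step 2. The step needs cross- over self-condensation (secured by an excess of the non-enolizable 14 and slow addition of 13), the E enal geometry that places ring A cis to C2 (the thermodynamic isomer, which can equilibrate in acid), and attack at C8a and not at C5 (C8a is para to OMe and unhindered, C5 lies between OMe and the side chain).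

**Compound list**

1 | (S)-4-benzyloxazolidin-2-one | O=C1N[C@@H](Cc2ccccc2)CO1 | starting material
2 | pent-4-enoyl chloride | C=CCCC(Cl)=O | starting material
3 | (S)-4-benzyl-3-(pent-4-enoyl)oxazolidin-2-one | C=CCCC(=O)N1C(=O)OC[C@@H]1Cc1ccccc1 | intermediate
4 | 4-(benzyloxy)-3-methoxybenzaldehyde (O-benzylvanillin) | COc1cc(C=O)ccc1OCc1ccccc1 | starting material
5 | Z-dibutylboron enolate of 3 (formed in the flask, not isolated) | C=CC/C=C(\OB(CCCC)CCCC)N1C(=O)OC[C@@H]1Cc1ccccc1 | intermediate
6 | dibutylboron aldolate of 7 (formed in the flask, not isolated) | C=CC[C@@H]([C@H](OB(CCCC)CCCC)c1ccc(OCc2ccccc2)c(OC)c1)C(=O)N1C(=O)OC[C@@H]1Cc1ccccc1 | intermediate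
7 | (S)-4-benzyl-3-[(S)-2-[(S)-[4-(benzyloxy)-3-methoxyphenyl](hydroxy)methyl]pent-4-enoyl]oxazolidin-2-one | C=CC[C@@H]([C@H](O)c1ccc(OCc2ccccc2)c(OC)c1)C(=O)N1C(=O)OC[C@@H]1Cc1ccccc1 | intermediate
8 | (1S,2R)-1-[4-(benzyloxy)-3-methoxyphenyl]-2-(prop-2-en-1-yl)propane-1,3-diol | C=CC[C@H](CO)[C@H](O)c1ccc(OCc2ccccc2)c(OC)c1 | intermediate
9 | (R)-2-[(S)-[4-(benzyloxy)-3-methoxyphenyl](hydroxy)methyl]pent-4-en-1-yl acetate | C=CC[C@H](COC(C)=O)[C@H](O)c1ccc(OCc2ccccc2)c(OC)c1 | intermediate
10 | (2R)-2-[(S)-[4-(benzyloxy)-3-methoxyphenyl](hydroxy)methyl]-4,5-dihydroxypentyl acetate, C4 epimers (formed in the flask, not isolated) | OCC(O)C[C@H](COC(C)=O)[C@H](O)c1ccc(OCc2ccccc2)c(OC)c1 | intermediate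
11 | (R)-2-[(S)-[4-(benzyloxy)-3-methoxyphenyl](hydroxy)methyl]-4-oxobutyl acetate (formed in the flask, not isolated) | O=CC[C@H](COC(C)=O)[C@H](O)c1ccc(OCc2ccccc2)c(OC)c1 | intermediate
12 | [(2S,3R)-2-[4-(benzyloxy)-3-methoxyphenyl]-5-hydroxyoxolan-3-yl]methyl acetate, anomeric mixture | CC(=O)OC[C@H]1CC(O)O[C@@H]1c1ccc(OCc2ccccc2)c(OC)c1 | intermediate
13 | [(2S,3R)-5-hydroxy-2-(4-hydroxy-3-methoxyphenyl)oxolan-3-yl]methyl acetate, anomeric mixture | CC(=O)OC[C@H]1CC(O)O[C@@H]1c1ccc(O)c(OC)c1 | intermediate
14 | vanillin (4-hydroxy-3-methoxybenzaldehyde) | COc1cc(C=O)ccc1O | starting material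
15 | [(2S,3R)-2-(4-hydroxy-3-methoxyphenyl)-2,3-dihydrofuran-3-yl]methyl acetate (formed in the flask, not isolated) | CC(=O)OC[C@H]1C=CO[C@@H]1c1ccc(O)c(OC)c1 | intermediate
16 | (2R,3S)-2-[(E)-1-formyl-2-(4-hydroxy-3-methoxyphenyl)ethenyl]-3-hydroxy-3-(4-hydroxy-3-methoxyphenyl)propyl acetate (formed in the flask, not isolated) | O=C/C(=C/c1ccc(O)c(OC)c1)[C@H](COC(C)=O)[C@H](O)c1ccc(O)c(OC)c1 | intermediate
17 | (R)-2-[(E)-1-formyl-2-(4-hydroxy-3-methoxyphenyl)ethenyl]-3-(3-methoxy-4-oxocyclohexa-2,5-dien-1-ylidene)propyl acetate (formed in the flask, not isolated) | COC1=CC(=C[C@@H](COC(C)=O)/C(C=O)=C\c2ccc(O)c(OC)c2)C=CC1=O | intermediate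
18 | [(1S,2R)-3-formyl-7-hydroxy-1-(4-hydroxy-3-methoxyphenyl)-6-methoxy-1,2-dihydronaphthalen-2-yl]methyl acetate | COc1cc([C@H]2c3cc(O)c(OC)cc3C=C(C=O)[C@@H]2COC(C)=O)ccc1O | target

**Step count and risks**

Total step count: 7. Longest linear sequence: 7 steps (from 1 and 2 to 18); vanillin 14 enters in the last step.

Steps most likely to fail:

Step 7 (new method). What may go wrong: the enol ether from 13 may condense with its own oxocarbenium ion, or the benzylic C1–O bond may ionize and eliminate before the cross-condensation, so that material is lost to oligomers and the C2 stereocenter is eroded. The fallback is stepwise, uses known reactions and keeps both phenols benzylated. It sets out from 12, so step 6 is not run. 12 and 4 are condensed under enamine catalysis (pyrrolidine, PhCO2H, CH2Cl2, rt; amine-catalysed cross-aldol condensation) to (2R,3S)-3-[4-(benzyloxy)-3-methoxyphenyl]-2-[(E)-2-[4-(benzyloxy)-3-methoxyphenyl]-1-formylethenyl]-3-hydroxypropyl acetate F1. CF3CO2H in CH2Cl2 at 0 °C should then close ring B by the known benzylic cation Friedel–Crafts cyclization, trans-selectively, to [(1S,2R)-7-(benzyloxy)-1-[4-(benzyloxy)-3-methoxyphenyl]-3-formyl-6-methoxy-1,2-dihydronaphthalen-2-yl]methyl acetate F2. Both benzyl ethers are removed without reduction by BCl3 and pentamethylbenzene in CH2Cl2 at −78 °C, which comes back to the route at 18.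

Step 6. What may go wrong: over-reduction, that is hydrogenolysis of the benzylic C–O bond of the lactol ring alongside the O-benzyl group. The fallback moves the deprotection behind the annulation and makes it non-reductive. It sets out from 12, which is taken with 14 through the acid conditions of step 7 to [(1S,2R)-1-[4-(benzyloxy)-3-methoxyphenyl]-3-formyl-7-hydroxy-6-methoxy-1,2-dihydronaphthalen-2-yl]methyl acetate F3. The benzyl ether is then cleaved with BCl3 and pentamethylbenzene (CH2Cl2, −78 °C), which comes back to the route at 18.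

Step 4. What may go wrong: loss of site selectivity (acetylation of the benzylic hydroxyl or of both hydroxyls) or acetyl migration. The fallback replaces kinetic selectivity by protecting-group differentiation. It sets out from 7, whose secondary hydroxyl is silylated (Et3SiOTf, 2,6-lutidine, CH2Cl2, −78 °C) to (S)-4-benzyl-3-[(S)-2-[(S)-[4-(benzyloxy)-3-methoxyphenyl][(triethylsilyl)oxy]methyl]pent-4-enoyl]oxazolidin-2-one F4. LiBH4 (THF, MeOH, 0 °C) cleaves the auxiliary to (R)-2-[(S)-[4-(benzyloxy)-3-methoxyphenyl][(triethylsilyl)oxy]methyl]pent-4-en-1-ol F5. Ac2O, pyridine and DMAP give (R)-2-[(S)-[4-(benzyloxy)-3-methoxyphenyl][(triethylsilyl)oxy]methyl]pent-4-en-1-yl acetate F6. HF·pyridine (THF, 0 °C) removes the silyl group and comes back to the route at 9.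

Further compounds
F1 | step 7 | (2R,3S)-3-[4-(benzyloxy)-3-methoxyphenyl]-2-[(E)-2-[4-(benzyloxy)-3-methoxyphenyl]-1-formylethenyl]-3-hydroxypropyl acetate | O=C/C(=C/c1ccc(OCc2ccccc2)c(OC)c1)[C@H](COC(C)=O)[C@H](O)c1ccc(OCc2ccccc2)c(OC)c1
F2 | step 7 | [(1S,2R)-7-(benzyloxy)-1-[4-(benzyloxy)-3-methoxyphenyl]-3-formyl-6-methoxy-1,2-dihydronaphthalen-2-yl]methyl acetate | COc1cc([C@H]2c3cc(OCc4ccccc4)c(OC)cc3C=C(C=O)[C@@H]2COC(C)=O)ccc1OCc1ccccc1
F3 | step 6 | [(1S,2R)-1-[4-(benzyloxy)-3-methoxyphenyl]-3-formyl-7-hydroxy-6-methoxy-1,2-dihydronaphthalen-2-yl]methyl acetate | COc1cc([C@H]2c3cc(O)c(OC)cc3C=C(C=O)[C@@H]2COC(C)=O)ccc1OCc1ccccc1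
F4 | step 4 | (S)-4-benzyl-3-[(S)-2-[(S)-[4-(benzyloxy)-3-methoxyphenyl][(triethylsilyl)oxy]methyl]pent-4-enoyl]oxazolidin-2-one | C=CC[C@@H]([C@H](O[Si](CC)(CC)CC)c1ccc(OCc2ccccc2)c(OC)c1)C(=O)N1C(=O)OC[C@@H]1Cc1ccccc1
F5 | step 4 | (R)-2-[(S)-[4-(benzyloxy)-3-methoxyphenyl][(triethylsilyl)oxy]methyl]pent-4-en-1-ol | C=CC[C@H](CO)[C@H](O[Si](CC)(CC)CC)c1ccc(OCc2ccccc2)c(OC)c1
F6 | step 4 | (R)-2-[(S)-[4-(benzyloxy)-3-methoxyphenyl][(triethylsilyl)oxy]methyl]pent-4-en-1-yl acetate | C=CC[C@H](COC(C)=O)[C@H](O[Si](CC)(CC)CC)c1ccc(OCc2ccccc2)c(OC)c1
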